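**Plan**
- Retrosynthesis: after removal of a phenol protecting group, ring A is cut at C7a–C3a and C5–C4 (a CO2 bridge is added back), which leads to a 6-allyl-4-methoxy-2-pyrone bound through its 3-oxygen to a 1-aryl-2-(aryloxymethyl)but-3-ynyl group. Further cuts are the pyrone C3–O bond, the eugenyl O–CH2 bond and the C2–C3 bond.
- Enabling feature: ring A (C3a, C4, C5, C6, C7, C7a) carries O1 on C7a, OMe on C7, allyl on C5, H on C4 and C6 and the C3 branch on C3a. This is the pattern of a 3,4-dioxygenated 6-allylpyrone (C3 to C7a, C4 to C7, C6 to C5) plus an alkyne (to C3a and C4) held by the three-atom O1–C2–C3 tether.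
- Forward: C2–C3 is made first by an auxiliary-controlled aldol, the eugenyl ether is attached by Mitsunobu reaction, and the pyrone (built separately, allyl group installed by Stille coupling) is attached through oxygen by carbenoid O–H insertion. Ring A and the dihydrofuran then close together; ring B and the eugenyl ring are bought.
- Stereochemistry: both centres (C2 S, C3 R) come from the syn-aldol under control of (S)-4-benzyloxazolidin-2-one and are carried through unchanged, since no later step makes or breaks a bond at either.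

Key step: step 14

Remark: ring positions follow 2,3-dihydrobenzofuran numbering (O1, C2, C3, C3a, C4–C7, C7a); the SMILES is read as the 2,3-trans isomer, (2S,3R).

**Route**

Step 1
Reactants: 1 4-(trimethylsilyl)but-3-yn-1-ol
Product: 3 4-(trimethylsilyl)but-3-ynoic acid, via aldehyde 2 (not isolated)
Conditions: CrO3, H2SO4, H2O, acetone, 0 °C
Reagents that add atoms: water, O
Why: Jones oxidation takes the primary alcohol through aldehyde 2 and its hydrate to the carboxylic acid, and the silyl-capped alkyne is inert to aqueous hexavalent chromium at 0 °C.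

Step 2
Reactants: 3 4-(trimethylsilyl)but-3-ynoic acid; 4 (S)-4-benzyloxazolidin-2-one
Product: 6 (S)-4-benzyl-3-[4-(trimethylsilyl)but-3-ynoyl]oxazolidin-2-one, via acid chloride 5 (not isolated)
Conditions: (COCl)2, cat. DMF, CH2Cl2, 0 °C to rt; then 4 pre-treated with n-BuLi, THF, −78 °C
Reagents that add atoms: none
Why: N-Acylation of the lithiated oxazolidinone by the acid chloride is fast at −78 °C and uses no amine base, which should keep the 3-alkynoyl unit from isomerising to the allenoyl isomer.

Step 3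
Reactants: 7 vanillin (4-hydroxy-3-methoxybenzaldehyde)
Product: 8 3-methoxy-4-(methoxymethoxy)benzaldehyde
Conditions: MOMCl, iPr2NEt, CH2Cl2, 0 °C to rt
Reagents that add atoms: chloromethyl methyl ether (MOMCl), COCCl
Why: O-Alkylation of the phenol by the alkoxymethyl chloride (MOM protection, a Williamson-type substitution) masks the acidic hydroxyl for the enolate, hydride, Mitsunobu and carbenoid steps and is removable by mild acid at the end.

Step 4
Reactants: 6 (S)-4-benzyl-3-[4-(trimethylsilyl)but-3-ynoyl]oxazolidin-2-one; 8 3-methoxy-4-(methoxymethoxy)benzaldehyde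
Product: 11 (S)-4-benzyl-3-{(2S,3S)-3-hydroxy-3-[3-methoxy-4-(methoxymethoxy)phenyl]-2-[(trimethylsilyl)ethynyl]propanoyl}oxazolidin-2-one, via dibutylboron Z-enolate 9 (not isolated), via dibutylboron aldolate 10 (not isolated)
Conditions: Bu2BOTf, iPr2NEt, CH2Cl2, −78 to 0 °C; then 8, −78 to 0 °C; pH 7 buffer, MeOH, H2O2, 0 °C
Reagents that add atoms: none
Why: Evans syn-aldol reaction: soft enolisation gives the Z-boron enolate 9, which adds to the aldehyde through a chair Zimmerman–Traxler transition state on the face away from the benzyl group of the auxiliary, so that the two new centres should arise as (2S,3S) with the syn relation that becomes the 2,3-trans relation of the dihydrofuran.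

Step 5
Reactants: 11 aldol adduct
Product: 12 (1S,2R)-1-[3-methoxy-4-(methoxymethoxy)phenyl]-2-[(trimethylsilyl)ethynyl]propane-1,3-diol
Conditions: LiBH4, MeOH (1 equiv), THF, 0 °C
Reagents that add atoms: none
Why: Reductive cleavage of the N-acyl oxazolidinone by LiBH4 delivers the primary alcohol and returns the auxiliary without a base strong enough to epimerise the propargylic centre or to desilylate the alkyne.

Step 6
Reactants: 12 diol; 13 eugenol (4-allyl-2-methoxyphenol)
Product: 14 (1S,2R)-2-[(4-allyl-2-methoxyphenoxy)methyl]-1-[3-methoxy-4-(methoxymethoxy)phenyl]-4-(trimethylsilyl)but-3-yn-1-ol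
Conditions: PPh3, DIAD, THF, 0 °C to rt
Reagents that add atoms: none
Why: Mitsunobu etherification activates the unhindered primary hydroxyl in preference to the hindered secondary benzylic one and the phenol displaces the oxyphosphonium group at CH2, so no stereocentre is involved.

Step 7
Reactants: 15 4-hydroxy-6-methyl-2H-pyran-2-one
Product: 16 6-methyl-2-oxo-2H-pyran-4-yl acetate
Conditions: Ac2O, Et3N, CH2Cl2, 0 °C
Reagents that add atoms: acetic anhydride, CC(=O)OC(C)=O
Why: O-Acylation of the vinylogous acid masks the enol so that the ring is deactivated towards ionic bromination in the next step.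

Step 8
Reactants: 16 6-methyl-2-oxo-2H-pyran-4-yl acetate
Product: 17 6-(bromomethyl)-2-oxo-2H-pyran-4-yl acetate
Conditions: NBS, AIBN (cat.), PhCF3, reflux
Reagents that add atoms: N-bromosuccinimide, O=C1CCC(=O)N1Br
Why: Wohl–Ziegler bromination: the 6-methyl group is the vinylogous benzylic position of the pyrone and gives a stabilised radical, so bromine should enter there.

Step 9
Reactants: 17 6-(bromomethyl)-2-oxo-2H-pyran-4-yl acetate
Product: 18 6-allyl-2-oxo-2H-pyran-4-yl acetate
Conditions: Bu3SnCH=CH2, Pd(PPh3)4 (cat.), THF, 60 °C; aq. KF work-up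
Reagents that add atoms: tributyl(vinyl)stannane, C=C[Sn](CCCC)(CCCC)CCCC
Why: Stille coupling of the benzylic-type bromide (oxidative addition to zerovalent palladium, transmetalation from tin, reductive elimination) joins the vinyl group to the CH2 and thus builds the 6-allyl group under neutral conditions that should not move the double bond into conjugation.

Step 10
Reactants: 18 6-allyl-2-oxo-2H-pyran-4-yl acetate
Product: 19 6-allyl-4-hydroxy-2H-pyran-2-one
Conditions: K2CO3, MeOH, 0 °C; then 1 M HCl
Reagents that add atoms: none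
Why: Base-mediated methanolysis (transesterification) of the enol acetate is fast at 0 °C and leaves the product as its pyronate anion, which resists both ring opening and deprotonation at the allylic CH2 until it is acidified.

Step 11
Reactants: 19 6-allyl-4-hydroxy-2H-pyran-2-one
Product: 20 6-allyl-3-diazo-2H-pyran-2,4(3H)-dione
Conditions: 4-acetamidobenzenesulfonyl azide, Et3N, MeCN, 0 °C
Reagents that add atoms: 4-acetamidobenzenesulfonyl azide, CC(=O)Nc1ccc(cc1)S(=O)(=O)N=[N+]=[N-]
Why: Regitz diazo transfer from the sulfonyl azide to the enolate of the cyclic 1,3-dicarbonyl system places the diazo group on C3, the only carbon flanked by both carbonyl groups.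

Step 12
Reactants: 14 secondary alcohol; 20 6-allyl-3-diazo-2H-pyran-2,4(3H)-dione
Product: 21 6-allyl-3-{[(1S,2R)-2-[(4-allyl-2-methoxyphenoxy)methyl]-1-[3-methoxy-4-(methoxymethoxy)phenyl]-4-(trimethylsilyl)but-3-yn-1-yl]oxy}-4-hydroxy-2H-pyran-2-one
Conditions: Rh2(OAc)4 (2 mol %), PhF, 60 °C, slow addition of 20 to 14
Reagents that add atoms: none
Why: Carbenoid O–H insertion: Rh2(OAc)4 turns the diazo dione into an electrophilic rhodium carbenoid that is trapped by the hydroxyl oxygen (oxonium ylide, then proton shift and enolisation to the 4-hydroxypyrone); the carbinol C–O bond is not broken, so the S centre is retained, and the silyl cap should keep the alkyne out of the reaction.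

Step 13
Reactants: 21 silylated 4-hydroxypyrone ether
Product: 23 6-allyl-3-{[(1S,2R)-2-[(4-allyl-2-methoxyphenoxy)methyl]-1-[3-methoxy-4-(methoxymethoxy)phenyl]but-3-yn-1-yl]oxy}-4-methoxy-2H-pyran-2-one, via desilylated hydroxypyrone 22 (not isolated)
Conditions: K2CO3, MeOH, rt; evaporate; Me2SO4, acetone, rt
Reagents that add atoms: dimethyl sulfate, COS(=O)(=O)OC
Why: Methanolysis of the alkynyl–silicon bond by K2CO3/MeOH is carried out while the pyrone is protected as its 4-oxido anion, and O-alkylation of that anion with Me2SO4 in acetone (the classical conditions that favour 4-methoxy-2-pyrones over 2-methoxy-4-pyrones) then fixes the diene.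

Step 14
Reactants: 23 pyrone–alkyne precursor
Product: 25 (2S,3R)-5-allyl-3-[(4-allyl-2-methoxyphenoxy)methyl]-7-methoxy-2-[3-methoxy-4-(methoxymethoxy)phenyl]-2,3-dihydrobenzofuran, via bridged bicyclic lactone 24 (not isolated)
Conditions: degassed toluene (0.01 M), BHT (cat.), sealed tube, 170 °C
Reagents that add atoms: none
Why: On heating, the 2-pyrone acts as the diene and the tethered terminal alkyne as the dienophile in an intramolecular Diels–Alder reaction that joins pyrone C3 to the internal alkyne carbon (C7a–C3a) and pyrone C6 to the terminal carbon (C5–C4), giving the 2-oxabicyclo[2.2.2]octadienone 24, which then expels CO2 by retro-Diels–Alder reaction and becomes benzene ring A of 25. The closest known reaction type is the thermal cycloaddition of 2-pyrones to tethered alkynes followed by decarboxylative aromatisation to annulated benzenes. The dihydrofuran closes as the five-membered ring spanned by the three-atom O–CH(Ar)–CH tether in the same cycloaddition (a type 1 intramolecular cycloaddition, tether on a diene terminus), and ring A closes as the six-membered carbocycle of the [4+2] event. No lasting stereocentre is created: the two bridgehead centres of 24 are erased on aromatisation, so either face of the pyrone may react, and the two tether centres are untouched because no bond to them is made or broken. The step needs regiocontrol, which the short tether enforces since only the internal alkyne carbon can reach pyrone C3, and chemoselectivity for the alkyne over the two allyl alkenes, which the five-ring-forming geometry and high dilution should secure. Acid-free conditions in an apolar solvent are chosen so that the benzylic pyronyl ether should not ionise before it has cyclised.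

Step 15
Reactants: 25 MOM ether of the target
Product: 26 4-{(2S,3R)-5-allyl-3-[(4-allyl-2-methoxyphenoxy)methyl]-7-methoxy-2,3-dihydrobenzofuran-2-yl}-2-methoxyphenol (CNP0138854.1)
Conditions: HCl (cat.), MeOH, rt to 40 °C
Reagents that add atoms: none
Why: Acid-catalysed acetal exchange with methanol removes the MOM group under conditions that should leave the allyl groups and the trans-dihydrobenzofuran unchanged.

**Compound list**
1 | 4-(trimethylsilyl)but-3-yn-1-ol | C[Si](C)(C)C#CCCO | starting material
2 | 4-(trimethylsilyl)but-3-ynal | C[Si](C)(C)C#CCC=O | intermediate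
3 | 4-(trimethylsilyl)but-3-ynoic acid | C[Si](C)(C)C#CCC(=O)O | intermediate
4 | (S)-4-benzyloxazolidin-2-one | O=C1N[C@@H](Cc2ccccc2)CO1 | starting material
5 | 4-(trimethylsilyl)but-3-ynoyl chloride | C[Si](C)(C)C#CCC(=O)Cl | intermediate
6 | (S)-4-benzyl-3-[4-(trimethylsilyl)but-3-ynoyl]oxazolidin-2-one | C[Si](C)(C)C#CCC(=O)N1C(=O)OC[C@@H]1Cc1ccccc1 | intermediate
7 | vanillin (4-hydroxy-3-methoxybenzaldehyde) | COc1cc(C=O)ccc1O | starting material
8 | 3-methoxy-4-(methoxymethoxy)benzaldehyde | COCOc1ccc(C=O)cc1OC | intermediate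
9 | dibutylboron Z-enolate of 6: (S)-4-benzyl-3-[(Z)-1-(dibutylboryloxy)-4-(trimethylsilyl)but-1-en-3-ynyl]oxazolidin-2-one | CCCCB(CCCC)O/C(=C\C#C[Si](C)(C)C)N1C(=O)OC[C@@H]1Cc1ccccc1 | intermediate
10 | dibutylboron aldolate (O-dibutylboryl derivative of 11) | O=C(N1C(=O)OC[C@@H]1Cc1ccccc1)[C@@H](C#C[Si](C)(C)C)[C@H](OB(CCCC)CCCC)c1ccc(OCOC)c(OC)c1 | intermediate
11 | (S)-4-benzyl-3-{(2S,3S)-3-hydroxy-3-[3-methoxy-4-(methoxymethoxy)phenyl]-2-[(trimethylsilyl)ethynyl]propanoyl}oxazolidin-2-one | O=C(N1C(=O)OC[C@@H]1Cc1ccccc1)[C@@H](C#C[Si](C)(C)C)[C@H](O)c1ccc(OCOC)c(OC)c1 | intermediate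
12 | (1S,2R)-1-[3-methoxy-4-(methoxymethoxy)phenyl]-2-[(trimethylsilyl)ethynyl]propane-1,3-diol | OC[C@@H](C#C[Si](C)(C)C)[C@H](O)c1ccc(OCOC)c(OC)c1 | intermediate
13 | eugenol (4-allyl-2-methoxyphenol) | C=CCc1ccc(O)c(OC)c1 | starting material
14 | (1S,2R)-2-[(4-allyl-2-methoxyphenoxy)methyl]-1-[3-methoxy-4-(methoxymethoxy)phenyl]-4-(trimethylsilyl)but-3-yn-1-ol | C=CCc1ccc(OC[C@@H](C#C[Si](C)(C)C)[C@H](O)c2ccc(OCOC)c(OC)c2)c(OC)c1 | intermediate
15 | 4-hydroxy-6-methyl-2H-pyran-2-one | CC1=CC(O)=CC(=O)O1 | starting material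
16 | 6-methyl-2-oxo-2H-pyran-4-yl acetate | CC(=O)OC1=CC(=O)OC(C)=C1 | intermediate
17 | 6-(bromomethyl)-2-oxo-2H-pyran-4-yl acetate | CC(=O)OC1=CC(=O)OC(CBr)=C1 | intermediate
18 | 6-allyl-2-oxo-2H-pyran-4-yl acetate | C=CCC1=CC(OC(C)=O)=CC(=O)O1 | intermediate
19 | 6-allyl-4-hydroxy-2H-pyran-2-one | C=CCC1=CC(O)=CC(=O)O1 | intermediate
20 | 6-allyl-3-diazo-2H-pyran-2,4(3H)-dione | C=CCC1=CC(=O)C(=[N+]=[N-])C(=O)O1 | intermediate
21 | 6-allyl-3-{[(1S,2R)-2-[(4-allyl-2-methoxyphenoxy)methyl]-1-[3-methoxy-4-(methoxymethoxy)phenyl]-4-(trimethylsilyl)but-3-yn-1-yl]oxy}-4-hydroxy-2H-pyran-2-one | C=CCc1ccc(OC[C@@H](C#C[Si](C)(C)C)[C@H](OC2=C(O)C=C(CC=C)OC2=O)c2ccc(OCOC)c(OC)c2)c(OC)c1 | intermediate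
22 | 6-allyl-3-{[(1S,2R)-2-[(4-allyl-2-methoxyphenoxy)methyl]-1-[3-methoxy-4-(methoxymethoxy)phenyl]but-3-yn-1-yl]oxy}-4-hydroxy-2H-pyran-2-one (formed as its potassium salt) | C=CCc1ccc(OC[C@@H](C#C)[C@H](OC2=C(O)C=C(CC=C)OC2=O)c2ccc(OCOC)c(OC)c2)c(OC)c1 | intermediate
23 | 6-allyl-3-{[(1S,2R)-2-[(4-allyl-2-methoxyphenoxy)methyl]-1-[3-methoxy-4-(methoxymethoxy)phenyl]but-3-yn-1-yl]oxy}-4-methoxy-2H-pyran-2-one | C=CCc1ccc(OC[C@@H](C#C)[C@H](OC2=C(OC)C=C(CC=C)OC2=O)c2ccc(OCOC)c(OC)c2)c(OC)c1 | intermediate
24 | intramolecular [4+2] adduct of 23: 2-oxabicyclo[2.2.2]octa-5,7-dien-3-one whose bridgehead C4 (former pyrone C3) bears the tether oxygen, C5 the tether carbon, C8 the methoxy group and bridgehead C1 the allyl group (bridgehead configuration left open; either converges on 25) | C=CCc1ccc(OC[C@H]2C3=CC4(CC=C)C=C(OC)C3(O[C@@H]2c2ccc(OCOC)c(OC)c2)C(=O)O4)c(OC)c1 | intermediate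
25 | (2S,3R)-5-allyl-3-[(4-allyl-2-methoxyphenoxy)methyl]-7-methoxy-2-[3-methoxy-4-(methoxymethoxy)phenyl]-2,3-dihydrobenzofuran | C=CCc1ccc(OC[C@H]2c3cc(CC=C)cc(OC)c3O[C@@H]2c2ccc(OCOC)c(OC)c2)c(OC)c1 | intermediate
26 | 4-{(2S,3R)-5-allyl-3-[(4-allyl-2-methoxyphenoxy)methyl]-7-methoxy-2,3-dihydrobenzofuran-2-yl}-2-methoxyphenol | C=CCc1ccc(OC[C@H]2c3cc(CC=C)cc(OC)c3O[C@@H]2c2ccc(O)c(OC)c2)c(OC)c1 | target

**Step count**
Total: 15 steps. Longest linear sequence: 9 steps (steps 1, 2, 4, 5, 6, 12, 13, 14, 15 from 1; the pyrone branch, steps 7–15, is equally long).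

**Steps most likely to fail**

Step 4. What may go wrong is propargyl-to-allenyl isomerisation of the acyl imide during enolisation, and retro-aldol cleavage or epimerisation at the doubly activated α-carbon of the adduct. The fallback keeps the auxiliary but carries the future alkyne as a vinyl group; it sets out from 4 and 8 and comes back at 12. Auxiliary 4 would be acylated (n-BuLi, crotonyl chloride) to (S)-4-benzyl-3-[(E)-but-2-enoyl]oxazolidin-2-one F1. Its dibutylboron dienolate (Bu2BOTf, Et3N) would add to 8 through the α-carbon to give the syn α-vinyl aldol F2. LiBH4 would then give the vinyl diol F3, and 2,2-dimethoxypropane with PPTS the cis-acetonide F4. Cleavage of the vinyl group (OsO4 cat., NaIO4, 2,6-lutidine) would give the dioxane aldehyde F5, and CBr4/PPh3/Zn the dibromoalkene F6. Treatment with n-BuLi (2 equiv) followed by Me3SiCl would give the silylalkyne acetonide F7, from which aqueous AcOH would release diol 12.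

Step 12. What may go wrong is consumption of the rhodium carbenoid by cyclopropanation of the terminal alkenes, by a second insertion into the acidic enol hydroxyl of the product, or by Wolff rearrangement, before it meets the hindered secondary hydroxyl. The fallback forms the same C–O bond by cross-coupling instead of carbenoid insertion, again without touching the carbinol C–O bond; it sets out from 19 and 14 and comes back at 23. Pyrone 19 would be O-methylated (Me2SO4, K2CO3, acetone) to 6-allyl-4-methoxy-2H-pyran-2-one F8 and brominated at C3 (NBS, MeCN, 0 °C, dark) to 6-allyl-3-bromo-4-methoxy-2H-pyran-2-one F9. Palladium-catalysed C–O coupling of F9 with alcohol 14 (Pd2(dba)3, RockPhos, Cs2CO3, toluene, 80 °C) would give the silylated pyronyl ether F10, and AgNO3 (cat.) in aqueous acetone would remove the silyl group to give 23.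

Step 14. What may go wrong is reversible heterolysis of the electron-rich benzylic pyronyl ether during prolonged heating, which would scramble the aryl-bearing centre before the cycloaddition. The fallback gives up stereoretention at that centre and sets it under thermodynamic control after ring closure; it sets out from 23 and comes back at 26. The thermolysate, then a mixture of 25 and its 2-epimer, the (2R,3R)-cis MOM ether F11, would be deprotected as in step 15 to 26 and the cis-phenol F12. The mixture would be equilibrated with CF3CO2H in CH2Cl2, where reversible opening of the O1–C2 bond to a para-quinone methide and reclosure trans to the fixed C3 substituent should funnel F12 into 26.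

**Further compounds**
F1 | step 4 | (S)-4-benzyl-3-[(E)-but-2-enoyl]oxazolidin-2-one | C/C=C/C(=O)N1C(=O)OC[C@@H]1Cc1ccccc1
F2 | step 4 | (S)-4-benzyl-3-{(2S,3S)-2-ethenyl-3-hydroxy-3-[3-methoxy-4-(methoxymethoxy)phenyl]propanoyl}oxazolidin-2-one | O=C(N1C(=O)OC[C@@H]1Cc1ccccc1)[C@@H](C=C)[C@H](O)c1ccc(OCOC)c(OC)c1
F3 | step 4 | (1S,2R)-2-ethenyl-1-[3-methoxy-4-(methoxymethoxy)phenyl]propane-1,3-diol | OC[C@@H](C=C)[C@H](O)c1ccc(OCOC)c(OC)c1
F4 | step 4 | (4S,5R)-5-ethenyl-4-[3-methoxy-4-(methoxymethoxy)phenyl]-2,2-dimethyl-1,3-dioxane | CC1(C)OC[C@@H](C=C)[C@H](O1)c1ccc(OCOC)c(OC)c1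
F5 | step 4 | (4S,5R)-4-[3-methoxy-4-(methoxymethoxy)phenyl]-2,2-dimethyl-1,3-dioxane-5-carbaldehyde | CC1(C)OC[C@@H](C=O)[C@H](O1)c1ccc(OCOC)c(OC)c1
F6 | step 4 | (4S,5R)-5-(2,2-dibromoethenyl)-4-[3-methoxy-4-(methoxymethoxy)phenyl]-2,2-dimethyl-1,3-dioxane | CC1(C)OC[C@@H](C=C(Br)Br)[C@H](O1)c1ccc(OCOC)c(OC)c1
F7 | step 4 | (4S,5R)-4-[3-methoxy-4-(methoxymethoxy)phenyl]-2,2-dimethyl-5-[(trimethylsilyl)ethynyl]-1,3-dioxane | CC1(C)OC[C@@H](C#C[Si](C)(C)C)[C@H](O1)c1ccc(OCOC)c(OC)c1
F8 | step 12 | 6-allyl-4-methoxy-2H-pyran-2-one | C=CCC1=CC(OC)=CC(=O)O1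
F9 | step 12 | 6-allyl-3-bromo-4-methoxy-2H-pyran-2-one | C=CCC1=CC(OC)=C(Br)C(=O)O1
F10 | step 12 | 6-allyl-3-{[(1S,2R)-2-[(4-allyl-2-methoxyphenoxy)methyl]-1-[3-methoxy-4-(methoxymethoxy)phenyl]-4-(trimethylsilyl)but-3-yn-1-yl]oxy}-4-methoxy-2H-pyran-2-one | C=CCc1ccc(OC[C@@H](C#C[Si](C)(C)C)[C@H](OC2=C(OC)C=C(CC=C)OC2=O)c2ccc(OCOC)c(OC)c2)c(OC)c1
F11 | step 14 | (2R,3R)-5-allyl-3-[(4-allyl-2-methoxyphenoxy)methyl]-7-methoxy-2-[3-methoxy-4-(methoxymethoxy)phenyl]-2,3-dihydrobenzofuran | C=CCc1ccc(OC[C@H]2c3cc(CC=C)cc(OC)c3O[C@H]2c2ccc(OCOC)c(OC)c2)c(OC)c1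
F12 | step 14 | 4-{(2R,3R)-5-allyl-3-[(4-allyl-2-methoxyphenoxy)methyl]-7-methoxy-2,3-dihydrobenzofuran-2-yl}-2-methoxyphenol | C=CCc1ccc(OC[C@H]2c3cc(CC=C)cc(OC)c3O[C@H]2c2ccc(O)c(OC)c2)c(OC)c1
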